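**Plan**

- Retrosynthesis: the sulfate O–S bond and the two ring A benzyl ethers are cut first. Ring C is then opened at the aryl ether bond O1–C8a, the C3–C4 bond is cut back to an aldol pair, and the formyl carbon (future C4) is cut from C4a.
- Enabling feature: O1 of ring C links C2 to the ring A carbon C8a, which lies ortho to the C4 carbonyl. An enol oxygen on C2 of a 1,3-diketone and a bromine on C8a are therefore placed for a six-membered O-arylation, and ring A needs no free phenol at that position.
- Forward: ring A is prepared as bromo aldehyde 5, and ring B arrives with C2, C3 and the protected 3-oxygen as ketone 9. Aldol addition joins C3–C4, oxidation gives diketone 13, and copper-mediated closure forms ring C (14).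
- End game: acetal cleavage frees only the 3-hydroxyl, which is sulfated; hydrogenolysis of the benzyl ethers and protonation finish the route.
- Stereochemistry: the target has no stereocentre. The two centres formed in the aldol step are removed by the oxidation and enolisation that follow.

Key step: step 7

Assumption: the target is taken as the free hydrogen sulfate drawn; because aryl hydrogen sulfates hydrolyse under acid, the sulfate is carried as its potassium salt and protonated only in the last operation.

**Route**

Step 1
Reactants: 1 5-bromoresorcinol; 2 benzyl bromide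
Product: 3 1,3-bis(benzyloxy)-5-bromobenzene
Conditions: BnBr (2.2 equiv), K2CO3 (3 equiv), DMF, 60 °C
Reagents that add atoms: benzyl bromide (second equivalent, for the second ether), BrCc1ccccc1
Why: Twofold Williamson ether synthesis, in which each of the two phenoxides formed with K2CO3 displaces bromide from one molecule of benzyl bromide by SN2 while the aryl bromide stays inert.

Step 2
Reactants: 3 1,3-bis(benzyloxy)-5-bromobenzene
Product: 5 2,4-bis(benzyloxy)-6-bromobenzaldehyde, via aryl iminium chloride 4 (not isolated)
Conditions: POCl3, DMF, 0 °C → 75 °C; then H2O, 0 °C → rt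
Reagents that add atoms: N,N-dimethylformamide, CN(C)C=O; water, O
Why: Vilsmeier–Haack formylation, in which the chloroiminium ion should attack the position para to one benzyloxy group and ortho to the other (next to bromine) rather than the more crowded carbon between the two ethers, as is usual for 5-substituted resorcinol diethers, and water then hydrolyses the iminium salt to the aldehyde.

Step 3
Reactants: 6 2-bromo-1-(4-methoxyphenyl)ethanone
Product: 8 2-hydroxy-1-(4-methoxyphenyl)ethanone, via formate ester 7 (not isolated)
Conditions: HCO2Na, EtOH/H2O (4:1), reflux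
Reagents that add atoms: sodium formate, [Na+].[O-]C=O
Why: SN2 displacement of the activated α-bromide by formate followed by solvolysis of the labile formate ester in the same pot, a standard entry to α-hydroxy ketones that avoids the self-condensation seen with hydroxide.

Step 4
Reactants: 8 2-hydroxy-1-(4-methoxyphenyl)ethanone
Product: 9 2-(methoxymethoxy)-1-(4-methoxyphenyl)ethanone
Conditions: MOMCl, iPr2NEt, CH2Cl2, 0 °C → rt
Reagents that add atoms: chloromethyl methyl ether, COCCl
Why: Standard methoxymethyl ether formation (O-alkylation of the primary alcohol under amine base), giving an acetal that tolerates the enolate, oxidation and copper steps and can later be removed with acid beside benzyl ethers.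

Step 5
Reactants: 9 2-(methoxymethoxy)-1-(4-methoxyphenyl)ethanone; 5 2,4-bis(benzyloxy)-6-bromobenzaldehyde
Product: 12 3-[2,4-bis(benzyloxy)-6-bromophenyl]-3-hydroxy-2-(methoxymethoxy)-1-(4-methoxyphenyl)propan-1-one (syn/anti mixture; racemic), via lithium enolate 10 (not isolated), via lithium aldolate 11 (not isolated)
Conditions: LiN(iPr)2 (LDA), THF, −78 °C; then 5, −78 °C; AcOH, −78 °C
Reagents that add atoms: none
Why: Directed crossed aldol addition, in which kinetic deprotonation gives the chelated Z-enolate of the α-alkoxy ketone that adds to the non-enolisable aldehyde; the two new stereocentres form without control and are erased in step 6, and the cold acidic quench limits retro-aldol.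

Step 6
Reactants: 12 3-[2,4-bis(benzyloxy)-6-bromophenyl]-3-hydroxy-2-(methoxymethoxy)-1-(4-methoxyphenyl)propan-1-one
Product: 13 1-[2,4-bis(benzyloxy)-6-bromophenyl]-2-(methoxymethoxy)-3-(4-methoxyphenyl)propane-1,3-dione (racemic; readily enolised)
Conditions: Dess–Martin periodinane, CH2Cl2, 0 °C → rt
Reagents that add atoms: none
Why: Dess–Martin oxidation of the secondary benzylic alcohol to the ketone under nearly neutral conditions should give the 2-alkoxy-1,3-diketone without touching the acetal, the benzyl ethers or the aryl bromide.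

Step 7
Reactants: 13 1-[2,4-bis(benzyloxy)-6-bromophenyl]-2-(methoxymethoxy)-3-(4-methoxyphenyl)propane-1,3-dione
Product: 14 5,7-bis(benzyloxy)-3-(methoxymethoxy)-2-(4-methoxyphenyl)-4H-chromen-4-one
Conditions: CuI (10 mol %), 1,10-phenanthroline (20 mol %), Cs2CO3 (2 equiv), DMF, 90 °C, Ar
Reagents that add atoms: none
Why: Intramolecular Ullmann-type O-arylation, in which Cs2CO3 forms the diketone enolate, phenanthroline-ligated monovalent copper binds the enolate oxygen and inserts into the ring A C–Br bond, and C–O reductive elimination from the resulting trivalent copper metallacycle forms O1–C8a. The closest known reaction type is the CuI-catalysed cyclisation of 1-(2-haloaryl)-1,3-diketones to chromones and flavones. Ring C closes as a six-membered ring in a 6-exo sense at the sp2 carbon C8a (the C–Br bond that breaks lies outside the new ring), through a seven-membered cupracycle that contracts to the six-membered pyranone. No stereocentre is formed, and the centre at C2 of the diketone disappears on enolisation. The step needs O- over C-arylation and the anisoyl oxygen over the aroyl oxygen; both are secured by ring size, since the central carbon or the other oxygen could only give a four-membered ring, and the coupling site was fixed in step 2 by placing the acyl carbon next to bromine. Uncatalysed nucleophilic aromatic substitution is not expected because both benzyloxy groups donate into the ring positions that would carry the negative charge, which is why the copper cycle is used.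

Step 8
Reactants: 14 5,7-bis(benzyloxy)-3-(methoxymethoxy)-2-(4-methoxyphenyl)-4H-chromen-4-one
Product: 15 5,7-bis(benzyloxy)-3-hydroxy-2-(4-methoxyphenyl)-4H-chromen-4-one
Conditions: HCl (cat., conc. aq), MeOH/THF, 50 °C
Reagents that add atoms: none
Why: Acid-catalysed transacetalisation of the methoxymethyl ether to methanol frees the 3-hydroxyl, while benzyl and methyl aryl ethers should survive dilute acid at this temperature.

Step 9
Reactants: 15 5,7-bis(benzyloxy)-3-hydroxy-2-(4-methoxyphenyl)-4H-chromen-4-one
Product: 17 potassium 5,7-bis(benzyloxy)-2-(4-methoxyphenyl)-4-oxo-4H-chromen-3-yl sulfate, via pyridinium sulfate salt 16 (not isolated)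
Conditions: SO3·pyridine, pyridine, 60 °C; then KOH, MeOH/H2O, 0 °C (to pH 8)
Reagents that add atoms: sulfur trioxide pyridine complex, [O-]S(=O)(=O)[n+]1ccccc1; potassium hydroxide, [K+].[OH-]
Why: O-Sulfation by sulfur trioxide transfer from the amine complex to the only free hydroxyl, followed by neutralisation to the potassium salt, which keeps the acid-labile sulfate as a stable anion and removes pyridine, an amine of the kind that retards benzyl ether hydrogenolysis on palladium.

Step 10
Reactants: 17 potassium 5,7-bis(benzyloxy)-2-(4-methoxyphenyl)-4-oxo-4H-chromen-3-yl sulfate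
Product: 19 kaempferide 3-O-sulfate (5,7-dihydroxy-2-(4-methoxyphenyl)-4-oxo-4H-chromen-3-yl hydrogen sulfate), via potassium kaempferide 3-sulfate 18 (not isolated)
Conditions: H2 (1 atm), 10% Pd/C, MeOH/THF, rt; filter; then HCl (1.0 equiv, aq), 0 °C; C18 desalting, lyophilisation
Reagents that add atoms: none
Why: Hydrogenolysis of the two benzyl aryl ethers over Pd/C under neutral conditions should leave the sulfate monoester anion, the aryl methyl ether and the chromone C2–C3 double bond intact, and one equivalent of strong acid in the cold then protonates the sulfate to the hydrogen sulfate drawn for the target.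

**Compound list**

1 | 5-bromoresorcinol (5-bromobenzene-1,3-diol) | Oc1cc(O)cc(Br)c1 | starting material
2 | benzyl bromide | BrCc1ccccc1 | starting material
3 | 1,3-bis(benzyloxy)-5-bromobenzene | Brc1cc(OCc2ccccc2)cc(OCc2ccccc2)c1 | intermediate
4 | N-{[2,4-bis(benzyloxy)-6-bromophenyl]methylidene}-N-methylmethanaminium chloride (aryl iminium chloride) | C[N+](C)=Cc1c(Br)cc(OCc2ccccc2)cc1OCc1ccccc1.[Cl-] | intermediate
5 | 2,4-bis(benzyloxy)-6-bromobenzaldehyde | O=Cc1c(Br)cc(OCc2ccccc2)cc1OCc1ccccc1 | intermediate
6 | 2-bromo-1-(4-methoxyphenyl)ethanone | COc1ccc(cc1)C(=O)CBr | starting material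
7 | 2-(4-methoxyphenyl)-2-oxoethyl formate (formate ester) | O=COCC(=O)c1ccc(OC)cc1 | intermediate
8 | 2-hydroxy-1-(4-methoxyphenyl)ethanone | OCC(=O)c1ccc(OC)cc1 | intermediate
9 | 2-(methoxymethoxy)-1-(4-methoxyphenyl)ethanone | COCOCC(=O)c1ccc(OC)cc1 | intermediate
10 | lithium (Z)-2-(methoxymethoxy)-1-(4-methoxyphenyl)ethen-1-olate (lithium enolate) | COCO/C=C(\[O-])c1ccc(OC)cc1.[Li+] | intermediate
11 | lithium 1-[2,4-bis(benzyloxy)-6-bromophenyl]-2-(methoxymethoxy)-3-(4-methoxyphenyl)-3-oxopropan-1-olate (lithium aldolate; diastereomer mixture) | COCOC(C([O-])c1c(Br)cc(OCc2ccccc2)cc1OCc1ccccc1)C(=O)c1ccc(OC)cc1.[Li+] | intermediate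
12 | 3-[2,4-bis(benzyloxy)-6-bromophenyl]-3-hydroxy-2-(methoxymethoxy)-1-(4-methoxyphenyl)propan-1-one (syn/anti mixture, racemic) | COCOC(C(O)c1c(Br)cc(OCc2ccccc2)cc1OCc1ccccc1)C(=O)c1ccc(OC)cc1 | intermediate
13 | 1-[2,4-bis(benzyloxy)-6-bromophenyl]-2-(methoxymethoxy)-3-(4-methoxyphenyl)propane-1,3-dione (racemic, readily enolised) | COCOC(C(=O)c1ccc(OC)cc1)C(=O)c1c(Br)cc(OCc2ccccc2)cc1OCc1ccccc1 | intermediate
14 | 5,7-bis(benzyloxy)-3-(methoxymethoxy)-2-(4-methoxyphenyl)-4H-chromen-4-one | COCOc1c(-c2ccc(OC)cc2)oc2cc(OCc3ccccc3)cc(OCc3ccccc3)c2c1=O | intermediate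
15 | 5,7-bis(benzyloxy)-3-hydroxy-2-(4-methoxyphenyl)-4H-chromen-4-one | COc1ccc(cc1)-c1oc2cc(OCc3ccccc3)cc(OCc3ccccc3)c2c(=O)c1O | intermediate
16 | pyridinium 5,7-bis(benzyloxy)-2-(4-methoxyphenyl)-4-oxo-4H-chromen-3-yl sulfate | COc1ccc(cc1)-c1oc2cc(OCc3ccccc3)cc(OCc3ccccc3)c2c(=O)c1OS(=O)(=O)[O-].c1cc[nH+]cc1 | intermediate
17 | potassium 5,7-bis(benzyloxy)-2-(4-methoxyphenyl)-4-oxo-4H-chromen-3-yl sulfate | COc1ccc(cc1)-c1oc2cc(OCc3ccccc3)cc(OCc3ccccc3)c2c(=O)c1OS(=O)(=O)[O-].[K+] | intermediate
18 | potassium 5,7-dihydroxy-2-(4-methoxyphenyl)-4-oxo-4H-chromen-3-yl sulfate (potassium kaempferide 3-sulfate) | COc1ccc(cc1)-c1oc2cc(O)cc(O)c2c(=O)c1OS(=O)(=O)[O-].[K+] | intermediate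
19 | kaempferide 3-O-sulfate, 5,7-dihydroxy-2-(4-methoxyphenyl)-4-oxo-4H-chromen-3-yl hydrogen sulfate | COc1ccc(-c2oc3cc(O)cc(O)c3c(=O)c2OS(=O)(=O)O)cc1 | target

**Step count**

Total: 10 steps. Longest linear sequence: 8 steps (1, 2, 5, 6, 7, 8, 9, 10 from 5-bromoresorcinol; equally 3, 4, 5–10 from the bromo ketone).

**Steps most likely to fail**

Step 7 (copper ring closure). Copper may insert only slowly into the electron-rich C–Br bond flanked by the acyl group, so that base-induced retro-Claisen cleavage of the 2-alkoxy diketone and protodebromination outrun O-arylation. The fallback changes the activating group to iodine, which should allow closure at much lower temperature; it sets out from 3 and comes back at 14. Compound 3 would undergo copper-catalysed aromatic Finkelstein exchange (CuI, NaI, trans-N,N'-dimethylcyclohexane-1,2-diamine, dioxane, 110 °C) to give 1,3-bis(benzyloxy)-5-iodobenzene F1. Formylation as in step 2 would give, through the iodoaryl iminium chloride F2, 2,4-bis(benzyloxy)-6-iodobenzaldehyde F3. Addition of enolate 10 as in step 5 would give, through the iodo lithium aldolate F4, the iodo aldol F5. Dess–Martin oxidation would then give the iodo diketone F6, which should close with CuI, 1,10-phenanthroline and Cs2CO3 in DMF near 50 °C to give 14.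

Step 5 (aldol addition). Addition to the hindered, electron-rich aldehyde may be incomplete, or the aldolate may revert by retro-aldol on warming or quenching. The fallback makes the C3–C4 bond irreversibly by acylation at the ketone oxidation level, which also removes the oxidation step; it sets out from 5 (with 9) and comes back at 13. Aldehyde 5 would be oxidised under Pinnick conditions (NaClO2, NaH2PO4, 2-methyl-2-butene, t-BuOH/H2O) to 2,4-bis(benzyloxy)-6-bromobenzoic acid F7. This acid would be converted with oxalyl chloride and catalytic DMF in CH2Cl2 into 2,4-bis(benzyloxy)-6-bromobenzoyl chloride F8. The acid chloride would C-acylate ketone 9 under soft enolisation (MgBr2·OEt2, iPr2NEt, CH2Cl2, rt, short contact time to spare the acetal), giving diketone 13 directly.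

Step 9 (sulfation). Sulfation of the hydrogen-bonded 3-hydroxyl, flanked by the carbonyl and the aryl group, may be incomplete, and the sulfate may hydrolyse during isolation of the polar salt. The fallback introduces the sulfate as a neutral, chromatographable diester; it sets out from 15 and comes back at 19, bypassing steps 9 and 10. Flavonol 15 would be treated with 2,2,2-trichloroethyl chlorosulfate (Et3N, DMAP, THF, 0 °C → rt) to give 5,7-bis(benzyloxy)-2-(4-methoxyphenyl)-4-oxo-4H-chromen-3-yl 2,2,2-trichloroethyl sulfate F9. Treatment with 10% Pd/C and HCO2NH4 in MeOH at rt would remove the trichloroethyl group by reductive β-elimination and both benzyl ethers by transfer hydrogenolysis in one operation, giving ammonium kaempferide 3-sulfate F10. One equivalent of HCl at 0 °C followed by C18 desalting would deliver 19.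

**Further compounds**

F1 | step 7 | 1,3-bis(benzyloxy)-5-iodobenzene | Ic1cc(OCc2ccccc2)cc(OCc2ccccc2)c1
F2 | step 7 | N-{[2,4-bis(benzyloxy)-6-iodophenyl]methylidene}-N-methylmethanaminium chloride (iodoaryl iminium chloride) | C[N+](C)=Cc1c(I)cc(OCc2ccccc2)cc1OCc1ccccc1.[Cl-]
F3 | step 7 | 2,4-bis(benzyloxy)-6-iodobenzaldehyde | O=Cc1c(I)cc(OCc2ccccc2)cc1OCc1ccccc1
F4 | step 7 | lithium 1-[2,4-bis(benzyloxy)-6-iodophenyl]-2-(methoxymethoxy)-3-(4-methoxyphenyl)-3-oxopropan-1-olate (iodo lithium aldolate) | COCOC(C([O-])c1c(I)cc(OCc2ccccc2)cc1OCc1ccccc1)C(=O)c1ccc(OC)cc1.[Li+]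
F5 | step 7 | 3-[2,4-bis(benzyloxy)-6-iodophenyl]-3-hydroxy-2-(methoxymethoxy)-1-(4-methoxyphenyl)propan-1-one (iodo aldol, diastereomer mixture) | COCOC(C(O)c1c(I)cc(OCc2ccccc2)cc1OCc1ccccc1)C(=O)c1ccc(OC)cc1
F6 | step 7 | 1-[2,4-bis(benzyloxy)-6-iodophenyl]-2-(methoxymethoxy)-3-(4-methoxyphenyl)propane-1,3-dione (iodo diketone) | COCOC(C(=O)c1ccc(OC)cc1)C(=O)c1c(I)cc(OCc2ccccc2)cc1OCc1ccccc1
F7 | step 5 | 2,4-bis(benzyloxy)-6-bromobenzoic acid | OC(=O)c1c(Br)cc(OCc2ccccc2)cc1OCc1ccccc1
F8 | step 5 | 2,4-bis(benzyloxy)-6-bromobenzoyl chloride | ClC(=O)c1c(Br)cc(OCc2ccccc2)cc1OCc1ccccc1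
F9 | step 9 | 5,7-bis(benzyloxy)-2-(4-methoxyphenyl)-4-oxo-4H-chromen-3-yl 2,2,2-trichloroethyl sulfate | COc1ccc(cc1)-c1oc2cc(OCc3ccccc3)cc(OCc3ccccc3)c2c(=O)c1OS(=O)(=O)OCC(Cl)(Cl)Cl
F10 | step 9 | ammonium 5,7-dihydroxy-2-(4-methoxyphenyl)-4-oxo-4H-chromen-3-yl sulfate (ammonium kaempferide 3-sulfate) | COc1ccc(cc1)-c1oc2cc(O)cc(O)c2c(=O)c1OS(=O)(=O)[O-].[NH4+]
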